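## Analysis of the target

The target 26 is a flavone: a 4H-chromen-4-one (rings A and C) with a 3,4-dihydroxyphenyl ring B at C2. It has no stereocentre, so nothing has to be controlled in space. Ring A is substituted at every position but C8: oxygen at C5, C6, C7 and C8a (O1), carbon at C4a, hydrogen at C8. The sulfate sits on O6, the middle and most hindered of three contiguous oxygens. The sensitive groups are the aryl hydrogen sulfate, which is cleaved by acid, and the two catechol-type arrays, which oxidize under base in air. The 5-hydroxyl is hydrogen-bonded to the C4 carbonyl and is the least reactive phenol.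

The difficulty is constitutional. One of five phenolic oxygens must be sulfated, and in the free flavone O7 and O4′ would react first. Ring A is also nearly symmetric about the C6···C8a axis, so ring C can in principle close onto either flanking oxygen and give the 5,6,7- or the 5,7,8-pattern.

The strategy rests on one feature: the ring A pattern is that of a 2-deoxyhexose redrawn as a carbocycle. Sugar C3–O and C4–O become O7 and O6 and can be protected differently from the start, and the deoxy carbon becomes C8.

## Retrosynthetic reasoning

**Debenzylation and sulfation.** The last operation removes the three benzyl ethers of 25 to give 26. Benzyl is used on O7, O3′ and O4′ because hydrogenolysis is neutral and leaves an aryl sulfate salt untouched. The S–O6 bond is cut next and leads to the catechol 24. The sulfate, the most fragile group, is thus carried through a single step. The forward reaction has to sulfate O6 and not O5, which the hydrogen bond from O5–H to the C4 carbonyl should secure.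

**Aromatic ring A from a carbinol oxidation.** 24 is traced to the α-hydroxy ketone 22 through the 5,6-dione 23, which is only a tautomer of 24. Ring A is therefore aromatized by oxidizing the C6 carbinol and letting two protons move, not by removing hydrogen from C7 and C8. The reason is that every ring A intermediate at the dihydro level is a β-benzyloxy ketone. A dehydrogenation that needs heat, acid or base would compete with loss of the C7 oxygen, which also aromatizes the ring but in the 7-deoxy series. A further gain is that O6 emerges as the one free, non-chelated hydroxyl. 22 comes from the silyl ether 21 by desilylation.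

**C4a=C8a unsaturation.** 21 is taken back to the tetrahydrochromenone 20 by adding hydrogen across C4a–C8a. The forward dehydrogenation is placed before O6 is unmasked for two reasons. The C8a hydrogen of 20 is allylic to the C5 enol and alpha to O1, so it is the most hydridic hydrogen present. Once the double bond is in place, O1 is a vinylic pyranone oxygen that can no longer leave by β-elimination when C6 is oxidized.

**O1–C2 bond.** Ring C of 20 is opened at O1–C2 to the hydroxy ynone 19, generated in the flask from the silyl ether 18. A cut at C2–C3 or C3–C4 would instead demand a condensation on a 1,3,5-tricarbonyl array. The forward reaction is a 6-endo-dig addition of an alcohol to an ynone, and it must use the C8a oxygen and not the C5 enol oxygen. The carbinol-versus-carbonyl difference created by the carbocyclization makes this possible, helped by the chelated enol, which turns the alkyne toward C8a.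

**C4a–C4 bond.** 18 is disconnected at C4a–C4, through the aldol 17, into the ketone 11 and the ynal 15. C4a is the only methylene alpha to the ketone of 11; the other alpha carbon carries the silyloxy group, so the kinetic enolate 16 should form at C4a. The aldehyde oxidation level of 15 is preferred to an acid derivative because an enolate adds to an ynal cleanly at the carbonyl, whereas alkynoyl electrophiles invite conjugate addition and pyrone formation in the flask. The price is one oxidation step. 15 is two steps from the aldehyde 12 by way of the dibromoalkene 13 and the acetylide 14.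

**C4a–C8a bond, the key disconnection.** 11 comes from the hydroxy ketone 10. 10 is opened between the carbinol carbon and the adjacent methylene, which reveals the keto aldehyde 9 and behind it the exocyclic enol ether 8 of a 2-deoxy sugar. This turns a hexasubstituted-benzene problem into the protection of a pyranoside. In 10 the ketone carbon is C5, the silyloxy carbon C6, the benzyloxy carbon C7, the ring methylene C8, the carbinol carbon C8a and the new methylene C4a. The forward reaction has to close a six-membered carbocycle without losing any of the four oxygens.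

**The sugar.** 8 arises by dehydrohalogenation of the iodide 7. 7 comes from the diol 5 by iodination at O6 (giving 6) and silylation at O4. 5 comes from the benzylidene acetal 4, whose precursor 3 has O3 as its only free hydroxyl, and 3 from the methyl glycoside 2 of 1. An ester on O4, which oxidative opening of 4 would give directly, would save two steps. It was set aside because an α-acyloxy ketone is a poor partner for amide bases, and because the ester would have to be cleaved by base at the stage of 21, where base removes the C7 oxygen. A silyl ether survives enolate formation and the quinone oxidant and is removed by fluoride.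

## Alternatives that were turned down

**Alternative 1:** The sulfate is disconnected at S–O7 of a five-membered cyclic sulfate spanning O6 and O7. Forward, the triol A2 (ring B masked as pivalates) would react with a sulfuryl transfer reagent and an amine base to give the 1,3,2-dioxathiole 2,2-dioxide A1, forming the O6–S and O7–S bonds and one new ring. Hydrolytic opening at S–O7 and ester cleavage would then give 26.
- For it: it starts from the intact flavone and needs perhaps four or five steps. It uses the greater acidity of O7, a vinylogous carboxylic acid and the better leaving group, to decide which S–O bond breaks. On step count and convergence it is far stronger than the chosen route.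
- Against it: A2 has two ortho-dihydroxy pairs, O5/O6 and O6/O7, and the reagent must choose the second. Aryl cyclic sulfates are strongly electrophilic at sulfur and are likely to be opened by halide, the amine or traces of water. The regiochemistry of opening rests on a modest acidity difference, and the wrong mode gives the 7-sulfate, an isomer that would be hard to separate from 26.
- In its place the chosen route offers a sulfate position fixed by constitution: O6 is the only free, non-chelated hydroxyl of 24 because it was the silyl-protected C4 oxygen of the sugar.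

**Alternative 2:** The C8a–O1 bond is disconnected, and ring A enters without oxygen at C8a. Forward, the 1,3-diketone A4 would be oxidized at a carbon anode in a fluorinated alcohol. The phenoxonium ion from the free 6-hydroxyl would be attacked at C8a, para to O6, by the enol oxygen, closing ring C and giving A3 after loss of a proton.
- For it: A4 is available by a short Claisen-type assembly. The key step makes a C–O bond by C–H functionalization without reagent waste. A3 carries exactly one free hydroxyl, at O6, which is an even cleaner sulfation substrate than 24. In step count it clearly wins.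
- Against it: the cation from a 2,6-dialkoxyphenol can be attacked at the two alkoxy-bearing ortho carbons as well as at the para carbon, leading to quinone monoketals and loss of a benzyl group. The enolized diketone and the electron-rich ring B should oxidize at potentials close to that of the phenol. A3 is a para-alkoxyphenol, more easily oxidized than A4, and would tend to go on to a quinone.
- In its place the chosen route offers a pivotal step that is a well-established reaction type, where this one would be development work without close precedent.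

**Alternative 3:** C4a–C4 and C8a–O are disconnected in one operation, and ring A enters as a 3,4,5-trioxygenated aryne. Forward, fluoride would release the aryne from the silyl triflate A7. The carboxylate oxygen of the arylpropiolic acid A6 would add to the aryne carbon remote from the C5 alkoxy group (C8a), and the aryl anion would then attack the carboxyl carbon. The net result is insertion into the C–O bond to give the ortho-hydroxyaryl ynone A5; no ring closes. A later 6-endo closure would give the flavone with O6 as a methoxymethyl ether.
- For it: it is convergent, addition to a 3-alkoxyaryne is regiochemically dependable, and ring closure of A5 is a standard flavone synthesis. O6 is marked simply by starting from a symmetric trioxygenated phenol whose middle oxygen is unique. In the cheapness of that differentiation and in step count it is stronger than the chosen route.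
- Against it: A7 is a pentasubstituted arene that needs its own four- or five-step synthesis. The aryl anion can be protonated by a second molecule of A6 faster than it attacks its own carboxyl carbon, which gives the aryl ester and not A5. A6 and A5 are Michael acceptors for fluoride and phenoxide and reaction partners for the aryne.
- In its place the chosen route brings all ring A oxygens in with the sugar and makes the only C–C bond to ring A by enolate chemistry at a position with no competitor.

Key step: step 8

## Route

Assumption: 25 and 26 are written as free hydrogen sulfates, as in the target structure; both would be handled as sodium salts, and 26 would be converted to the acid on an H+-form resin at 0 °C.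

Assumption: the α-methyl glycoside is drawn for 2–8; the β-anomer would serve equally, because C1 loses its configuration in step 8.

Step 1
Reactants: 1 2-deoxy-D-glucose
Product: 2 methyl 2-deoxy-α-D-arabino-hexopyranoside
Conditions: AcCl (cat.), MeOH, rt
Reagents that add atoms: methanol, CO
Why: Fischer glycosidation; the 2-deoxy sugar reacts at room temperature and equilibrates to the pyranosides, the axial α-anomer being favoured by the anomeric effect.

Step 2
Reactants: 2 methyl 2-deoxy-α-D-arabino-hexopyranoside
Product: 3 methyl 4,6-O-[(R)-benzylidene]-2-deoxy-α-D-arabino-hexopyranoside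
Conditions: PhCH(OMe)2, CSA (cat.), DMF, 50 °C, reduced pressure
Reagents that add atoms: benzaldehyde dimethyl acetal, COC(OC)c1ccccc1
Why: Acid-catalysed transacetalization closes the trans-fused 1,3-dioxane across O4 and O6 with equatorial phenyl and leaves O3 as the only free hydroxyl.

Step 3
Reactants: 3 methyl 4,6-O-[(R)-benzylidene]-2-deoxy-α-D-arabino-hexopyranoside
Product: 4 methyl 3-O-benzyl-4,6-O-[(R)-benzylidene]-2-deoxy-α-D-arabino-hexopyranoside
Conditions: NaH, BnBr, Bu4NI (cat.), DMF, 0 °C → rt
Reagents that add atoms: benzyl bromide, BrCc1ccccc1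
Why: Williamson etherification of the single free hydroxyl; O3, the future O7, receives the group that lasts to the final step.

Step 4
Reactants: 4 methyl 3-O-benzyl-4,6-O-[(R)-benzylidene]-2-deoxy-α-D-arabino-hexopyranoside
Product: 5 methyl 3-O-benzyl-2-deoxy-α-D-arabino-hexopyranoside
Conditions: TsOH·H2O (cat.), MeOH, rt; then Et3N
Reagents that add atoms: none
Why: Acetal exchange with methanol frees O4 and O6; in methanol any solvolysis at the acid-labile 2-deoxy anomeric centre only regenerates a methyl glycoside.

Step 5
Reactants: 5 methyl 3-O-benzyl-2-deoxy-α-D-arabino-hexopyranoside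
Product: 6 methyl 3-O-benzyl-2,6-dideoxy-6-iodo-α-D-arabino-hexopyranoside
Conditions: I2, PPh3, imidazole, toluene, 60 °C
Reagents that add atoms: iodine, II
Why: Garegg–Samuelsson (Appel-type) iodination; the primary alkoxyphosphonium ion is displaced by iodide in an SN2 step that the flanked secondary O4–H cannot match.

Step 6
Reactants: 6 methyl 3-O-benzyl-2,6-dideoxy-6-iodo-α-D-arabino-hexopyranoside
Product: 7 methyl 3-O-benzyl-4-O-(tert-butyldimethylsilyl)-2,6-dideoxy-6-iodo-α-D-arabino-hexopyranoside
Conditions: TBSOTf, 2,6-lutidine, CH2Cl2, 0 °C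
Reagents that add atoms: tert-butyldimethylsilyl trifluoromethanesulfonate, CC(C)(C)[Si](C)(C)OS(=O)(=O)C(F)(F)F
Why: Silylation of the hindered secondary hydroxyl with the silyl triflate; O4, the future O6, now carries a group that is orthogonal to benzyl, inert to amide bases and quinone oxidants, and removable by fluoride without base.

Step 7
Reactants: 7 methyl 3-O-benzyl-4-O-(tert-butyldimethylsilyl)-2,6-dideoxy-6-iodo-α-D-arabino-hexopyranoside
Product: 8 methyl 3-O-benzyl-4-O-(tert-butyldimethylsilyl)-2,6-dideoxy-α-D-arabino-hex-5-enopyranoside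
Conditions: KOt-Bu, THF, 0 °C → rt
Reagents that add atoms: none
Why: E2 dehydroiodination; the bulky alkoxide removes H5 anti to the primary iodide and gives the exocyclic enol ether, substitution being disfavoured.

Step 8
Reactants: 8 methyl 3-O-benzyl-4-O-(tert-butyldimethylsilyl)-2,6-dideoxy-α-D-arabino-hex-5-enopyranoside
Product: 10 (2S,3R)-3-(benzyloxy)-2-[(tert-butyldimethylsilyl)oxy]-5-hydroxycyclohexan-1-one, via acyclic 6-mercurio-5-oxohexanal 9 (not isolated)
Conditions: Hg(OCOCF3)2 (0.1 equiv), acetone/H2O (4:1), rt
Reagents that add atoms: water, O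
Why: This is a Ferrier carbocyclization, the established conversion of 6-deoxyhex-5-enopyranosides into oxygenated 5-hydroxycyclohexanones. Divalent mercury adds to the electron-rich exocyclic enol ether at the terminal carbon (sugar C6) and water adds at C5; the hemiketal collapses with opening of the pyranose ring and loss of methanol from C1 to give 9, a 1,5-keto aldehyde with mercury alpha to the ketone. This alpha-mercurio ketone reacts as a mercury enolate and adds to the aldehyde, forming the sugar C6–C1 bond, which is the C4a–C8a bond of ring A; the closure is 6-(enolendo)-exo-trig, and protonolysis of the mercury aldolate returns the catalyst. The one new stereocentre, the carbinol carbon, is set in a chair-like transition state and is expected mainly trans to the benzyloxy group, as is usual for this reaction; it is of no consequence because this carbon becomes sp2 in step 15. What the step must deliver is constitution: the nucleophilic carbon is fixed by the position of the mercury, the aldehyde is the only electrophile and only a six-membered ring can form, so the ketone (future C5) lies next to the silyloxy carbon (C6) and the carbinol (future C8a) next to the methylene (C8). The chemoselectivity needed, no β-elimination of the benzyloxy group from the transient aldehyde or of the new hydroxyl, is secured by the near-neutral aqueous acetone and the catalytic amount of Hg(OCOCF3)2, to which silyl and benzyl ethers are inert.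

Step 9
Reactants: 10 (2S,3R)-3-(benzyloxy)-2-[(tert-butyldimethylsilyl)oxy]-5-hydroxycyclohexan-1-one
Product: 11 (2S,3R)-3-(benzyloxy)-2-[(tert-butyldimethylsilyl)oxy]-5-[(triethylsilyl)oxy]cyclohexan-1-one
Conditions: Et3SiCl, imidazole, CH2Cl2, 0 °C
Reagents that add atoms: chlorotriethylsilane, CC[Si](Cl)(CC)CC
Why: Silylation of the carbinol under conditions too mild for β-elimination; the triethylsilyl ether keeps the future O1 out of the enolate chemistry and can later be cleaved in the presence of the bulkier silyl ether on O6.

Step 10
Reactants: 12 3,4-bis(benzyloxy)benzaldehyde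
Product: 13 1,2-bis(benzyloxy)-4-(2,2-dibromoethenyl)benzene
Conditions: CBr4, PPh3, CH2Cl2, 0 °C
Reagents that add atoms: tetrabromomethane, BrC(Br)(Br)Br
Why: Ramirez dibromo-olefination, the first half of the Corey–Fuchs sequence: a Wittig reaction of the dibromomethylene ylide with the aromatic aldehyde.

Step 11
Reactants: 13 1,2-bis(benzyloxy)-4-(2,2-dibromoethenyl)benzene
Product: 15 3-[3,4-bis(benzyloxy)phenyl]prop-2-ynal, via lithium arylacetylide 14 (not isolated)
Conditions: n-BuLi (2.1 equiv), THF, −78 °C; DMF, −78 → 0 °C; inverse quench into aq. KH2PO4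
Reagents that add atoms: N,N-dimethylformamide, CN(C)C=O
Why: Second half of the Corey–Fuchs sequence (bromine–lithium exchange, rearrangement of the carbenoid, deprotonation) followed by formylation of the acetylide; the buffered inverse quench releases the ynal without conjugate addition of the amine set free.

Step 12
Reactants: 11 (2S,3R)-3-(benzyloxy)-2-[(tert-butyldimethylsilyl)oxy]-5-[(triethylsilyl)oxy]cyclohexan-1-one; 15 3-[3,4-bis(benzyloxy)phenyl]prop-2-ynal
Product: 17 (2S,3R)-3-(benzyloxy)-6-{3-[3,4-bis(benzyloxy)phenyl]-1-hydroxyprop-2-yn-1-yl}-2-[(tert-butyldimethylsilyl)oxy]-5-[(triethylsilyl)oxy]cyclohexan-1-one, via lithium enolate 16 (not isolated)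
Conditions: LiN(i-Pr)2, THF, −78 °C; then 15, −78 °C; AcOH, −78 °C
Reagents that add atoms: none
Why: Kinetic deprotonation of an α-silyloxy ketone by the hindered amide should occur at the unhindered methylene C4a and not at the oxygen-bearing methine, and directed aldol addition to the non-enolizable ynal is a 1,2-addition that forms the C4a–C4 bond. The two new stereocentres (C4a and C4) are formed without control and are both erased in steps 13 and 15; the cold acidic quench guards against loss of the β-silyloxy group.

Step 13
Reactants: 17 (2S,3R)-3-(benzyloxy)-6-{3-[3,4-bis(benzyloxy)phenyl]-1-hydroxyprop-2-yn-1-yl}-2-[(tert-butyldimethylsilyl)oxy]-5-[(triethylsilyl)oxy]cyclohexan-1-one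
Product: 18 (2S,3R)-3-(benzyloxy)-6-{3-[3,4-bis(benzyloxy)phenyl]prop-2-ynoyl}-2-[(tert-butyldimethylsilyl)oxy]-5-[(triethylsilyl)oxy]cyclohexan-1-one
Conditions: Dess–Martin periodinane, NaHCO3, CH2Cl2, 0 °C → rt
Reagents that add atoms: none
Why: Dess–Martin oxidation of a β-hydroxy ketone to the 1,3-diketone under buffered neutral conditions; the product should exist as the hydrogen-bonded enol, which also shields the C5 carbonyl from enolizing toward C6.

Step 14
Reactants: 18 (2S,3R)-3-(benzyloxy)-6-{3-[3,4-bis(benzyloxy)phenyl]prop-2-ynoyl}-2-[(tert-butyldimethylsilyl)oxy]-5-[(triethylsilyl)oxy]cyclohexan-1-one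
Product: 20 (6S,7R)-7-(benzyloxy)-2-[3,4-bis(benzyloxy)phenyl]-6-[(tert-butyldimethylsilyl)oxy]-5-hydroxy-6,7,8,8a-tetrahydro-4H-chromen-4-one, via hydroxy ynone 19 (not isolated)
Conditions: CSA (0.2 equiv), CH2Cl2/MeOH (10:1), 0 °C → rt
Reagents that add atoms: none
Why: Acid should remove the triethylsilyl group well before the bulkier silyl ether, and the freed C8a hydroxyl adds 6-endo-dig to the acid-activated ynone, the known cyclization of β-hydroxy ynones to 2,3-dihydro-4H-pyran-4-ones; this forms O1–C2. In the chelated enol of 19 the C4 and C5 oxygens face each other, so the alkyne points to the C8a side and only the alcohol oxygen can reach C2.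

Step 15
Reactants: 20 (6S,7R)-7-(benzyloxy)-2-[3,4-bis(benzyloxy)phenyl]-6-[(tert-butyldimethylsilyl)oxy]-5-hydroxy-6,7,8,8a-tetrahydro-4H-chromen-4-one
Product: 21 (6S,7R)-7-(benzyloxy)-2-[3,4-bis(benzyloxy)phenyl]-6-[(tert-butyldimethylsilyl)oxy]-7,8-dihydro-4H-chromene-4,5(6H)-dione
Conditions: DDQ (1.2 equiv), 1,4-dioxane, rt → 50 °C
Reagents that add atoms: none
Why: Quinone dehydrogenation of a dihydropyranone to the pyranone, the reaction type that turns flavanones into flavones; hydride leaves C8a, where the cation is stabilized by O1 and by the C5 enol, and loss of the enol proton gives the C4a=C8a bond. O1 is then a vinylic pyranone oxygen and can no longer be expelled by β-elimination.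

Step 16
Reactants: 21 (6S,7R)-7-(benzyloxy)-2-[3,4-bis(benzyloxy)phenyl]-6-[(tert-butyldimethylsilyl)oxy]-7,8-dihydro-4H-chromene-4,5(6H)-dione
Product: 22 (6S,7R)-7-(benzyloxy)-2-[3,4-bis(benzyloxy)phenyl]-6-hydroxy-7,8-dihydro-4H-chromene-4,5(6H)-dione
Conditions: HF·pyridine, THF, 0 °C → rt
Reagents that add atoms: none
Why: Fluoride-driven cleavage of the α-keto silyl ether under weakly acidic, non-basic conditions, chosen because 21 and 22 are β-benzyloxy ketones that would lose the C7 oxygen on contact with base.

Step 17
Reactants: 22 (6S,7R)-7-(benzyloxy)-2-[3,4-bis(benzyloxy)phenyl]-6-hydroxy-7,8-dihydro-4H-chromene-4,5(6H)-dione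
Product: 24 7-(benzyloxy)-2-[3,4-bis(benzyloxy)phenyl]-5,6-dihydroxy-4H-chromen-4-one, via 5,6-dione 23 (not isolated)
Conditions: Dess–Martin periodinane (1.1 equiv), NaHCO3, CH2Cl2, 0 °C; aq. Na2S2O3/Na2S2O4 work-up
Reagents that add atoms: none
Why: Dess–Martin oxidation of the α-hydroxy ketone gives the 5,6-dione 23, a keto tautomer of the catechol; two proton shifts (from C7 to O6 and from C8 to O5) aromatize ring A with no C–O bond at risk. Any ortho-quinone from over-oxidation should be returned to 24 by the dithionite wash.

Step 18
Reactants: 24 7-(benzyloxy)-2-[3,4-bis(benzyloxy)phenyl]-5,6-dihydroxy-4H-chromen-4-one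
Product: 25 7-(benzyloxy)-2-[3,4-bis(benzyloxy)phenyl]-5-hydroxy-4-oxo-4H-chromen-6-yl hydrogen sulfate
Conditions: SO3·pyridine (4 equiv), pyridine, 45 °C; then aq. NaHCO3
Reagents that add atoms: sulfur trioxide–pyridine complex, [O-]S(=O)(=O)[n+]1ccccc1
Why: O-Sulfonation of a phenol by an amine–sulfur trioxide complex; the 5-hydroxyl is held in a hydrogen bond to the C4 carbonyl and O7, O3′ and O4′ are benzylated, so O6 is the only hydroxyl expected to react.

Step 19
Reactants: 25 7-(benzyloxy)-2-[3,4-bis(benzyloxy)phenyl]-5-hydroxy-4-oxo-4H-chromen-6-yl hydrogen sulfate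
Product: 26 2-(3,4-dihydroxyphenyl)-5,7-dihydroxy-4-oxo-4H-chromen-6-yl hydrogen sulfate
Conditions: H2 (1 atm), Pd/C (10 wt %), MeOH/THF, rt, on the sodium salt; then H+-form cation-exchange resin, 0 °C
Reagents that add atoms: none
Why: Hydrogenolysis of the three benzyl ethers; an aryl sulfate salt and the pyranone double bond should be inert under these neutral conditions.

## Compound list

1 | 2-deoxy-D-glucose | O=CC[C@@H](O)[C@H](O)[C@H](O)CO | starting material
2 | methyl 2-deoxy-α-D-arabino-hexopyranoside | OC[C@@H]1[C@H]([C@@H](C[C@H](O1)OC)O)O | intermediate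
3 | methyl 4,6-O-[(R)-benzylidene]-2-deoxy-α-D-arabino-hexopyranoside | c1ccccc1[C@@H]1OC[C@@H]2[C@H]([C@@H](C[C@H](O2)OC)O)O1 | intermediate
4 | methyl 3-O-benzyl-4,6-O-[(R)-benzylidene]-2-deoxy-α-D-arabino-hexopyranoside | c1ccccc1[C@@H]1OC[C@@H]2[C@H]([C@@H](C[C@H](O2)OC)OCc2ccccc2)O1 | intermediate
5 | methyl 3-O-benzyl-2-deoxy-α-D-arabino-hexopyranoside | OC[C@@H]1[C@H]([C@@H](C[C@H](O1)OC)OCc2ccccc2)O | intermediate
6 | methyl 3-O-benzyl-2,6-dideoxy-6-iodo-α-D-arabino-hexopyranoside | IC[C@@H]1[C@H]([C@@H](C[C@H](O1)OC)OCc2ccccc2)O | intermediate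
7 | methyl 3-O-benzyl-4-O-(tert-butyldimethylsilyl)-2,6-dideoxy-6-iodo-α-D-arabino-hexopyranoside | IC[C@@H]1[C@H]([C@@H](C[C@H](O1)OC)OCc2ccccc2)O[Si](C)(C)C(C)(C)C | intermediate
8 | methyl 3-O-benzyl-4-O-(tert-butyldimethylsilyl)-2,6-dideoxy-α-D-arabino-hex-5-enopyranoside | C=C1[C@H]([C@@H](C[C@H](O1)OC)OCc2ccccc2)O[Si](C)(C)C(C)(C)C | intermediate
9 | (3R,4S)-3-(benzyloxy)-4-[(tert-butyldimethylsilyl)oxy]-5-oxo-6-[(trifluoroacetoxy)mercurio]hexanal | O=CC[C@@H](OCc1ccccc1)[C@H](O[Si](C)(C)C(C)(C)C)C(=O)C[Hg]OC(=O)C(F)(F)F | intermediate (not isolated)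
10 | (2S,3R)-3-(benzyloxy)-2-[(tert-butyldimethylsilyl)oxy]-5-hydroxycyclohexan-1-one (C5 as formed) | O=C1[C@@H](O[Si](C)(C)C(C)(C)C)[C@H](OCc2ccccc2)CC(O)C1 | intermediate
11 | (2S,3R)-3-(benzyloxy)-2-[(tert-butyldimethylsilyl)oxy]-5-[(triethylsilyl)oxy]cyclohexan-1-one | O=C1[C@@H](O[Si](C)(C)C(C)(C)C)[C@H](OCc2ccccc2)CC(O[Si](CC)(CC)CC)C1 | intermediate
12 | 3,4-bis(benzyloxy)benzaldehyde | O=Cc1ccc(OCc2ccccc2)c(OCc2ccccc2)c1 | starting material
13 | 1,2-bis(benzyloxy)-4-(2,2-dibromoethenyl)benzene | BrC(Br)=Cc1ccc(OCc2ccccc2)c(OCc2ccccc2)c1 | intermediate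
14 | lithium [3,4-bis(benzyloxy)phenyl]acetylide | [Li]C#Cc1ccc(OCc2ccccc2)c(OCc2ccccc2)c1 | intermediate (not isolated)
15 | 3-[3,4-bis(benzyloxy)phenyl]prop-2-ynal | O=CC#Cc1ccc(OCc2ccccc2)c(OCc2ccccc2)c1 | intermediate
16 | lithium enolate of 11 (C4a=C5 enolate) | [Li]OC1=CC(O[Si](CC)(CC)CC)C[C@@H](OCc2ccccc2)[C@@H]1O[Si](C)(C)C(C)(C)C | intermediate (not isolated)
17 | (2S,3R)-3-(benzyloxy)-6-{3-[3,4-bis(benzyloxy)phenyl]-1-hydroxyprop-2-yn-1-yl}-2-[(tert-butyldimethylsilyl)oxy]-5-[(triethylsilyl)oxy]cyclohexan-1-one (diastereomers at the undefined centres) | O=C1[C@@H](O[Si](C)(C)C(C)(C)C)[C@H](OCc2ccccc2)CC(O[Si](CC)(CC)CC)C1C(O)C#Cc1ccc(OCc2ccccc2)c(OCc2ccccc2)c1 | intermediate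
18 | (2S,3R)-3-(benzyloxy)-6-{3-[3,4-bis(benzyloxy)phenyl]prop-2-ynoyl}-2-[(tert-butyldimethylsilyl)oxy]-5-[(triethylsilyl)oxy]cyclohexan-1-one (diketo form drawn, enolized) | O=C1[C@@H](O[Si](C)(C)C(C)(C)C)[C@H](OCc2ccccc2)CC(O[Si](CC)(CC)CC)C1C(=O)C#Cc1ccc(OCc2ccccc2)c(OCc2ccccc2)c1 | intermediate
19 | (2S,3R)-3-(benzyloxy)-6-{3-[3,4-bis(benzyloxy)phenyl]prop-2-ynoyl}-2-[(tert-butyldimethylsilyl)oxy]-5-hydroxycyclohexan-1-one | O=C1[C@@H](O[Si](C)(C)C(C)(C)C)[C@H](OCc2ccccc2)CC(O)C1C(=O)C#Cc1ccc(OCc2ccccc2)c(OCc2ccccc2)c1 | intermediate (not isolated)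
20 | (6S,7R)-7-(benzyloxy)-2-[3,4-bis(benzyloxy)phenyl]-6-[(tert-butyldimethylsilyl)oxy]-5-hydroxy-6,7,8,8a-tetrahydro-4H-chromen-4-one (C8a as formed) | O=C1C=C(c2ccc(OCc3ccccc3)c(OCc3ccccc3)c2)OC2C[C@@H](OCc3ccccc3)[C@H](O[Si](C)(C)C(C)(C)C)C(O)=C12 | intermediate
21 | (6S,7R)-7-(benzyloxy)-2-[3,4-bis(benzyloxy)phenyl]-6-[(tert-butyldimethylsilyl)oxy]-7,8-dihydro-4H-chromene-4,5(6H)-dione | O=C1C=C(c2ccc(OCc3ccccc3)c(OCc3ccccc3)c2)OC2=C1C(=O)[C@@H](O[Si](C)(C)C(C)(C)C)[C@H](OCc3ccccc3)C2 | intermediate
22 | (6S,7R)-7-(benzyloxy)-2-[3,4-bis(benzyloxy)phenyl]-6-hydroxy-7,8-dihydro-4H-chromene-4,5(6H)-dione | O=C1C=C(c2ccc(OCc3ccccc3)c(OCc3ccccc3)c2)OC2=C1C(=O)[C@@H](O)[C@H](OCc3ccccc3)C2 | intermediate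
23 | (7R)-7-(benzyloxy)-2-[3,4-bis(benzyloxy)phenyl]-7,8-dihydro-4H-chromene-4,5,6-trione | O=C1C=C(c2ccc(OCc3ccccc3)c(OCc3ccccc3)c2)OC2=C1C(=O)C(=O)[C@H](OCc3ccccc3)C2 | intermediate (not isolated)
24 | 7-(benzyloxy)-2-[3,4-bis(benzyloxy)phenyl]-5,6-dihydroxy-4H-chromen-4-one | O=c1cc(-c2ccc(OCc3ccccc3)c(OCc3ccccc3)c2)oc2cc(OCc3ccccc3)c(O)c(O)c12 | intermediate
25 | 7-(benzyloxy)-2-[3,4-bis(benzyloxy)phenyl]-5-hydroxy-4-oxo-4H-chromen-6-yl hydrogen sulfate | O=c1cc(-c2ccc(OCc3ccccc3)c(OCc3ccccc3)c2)oc2cc(OCc3ccccc3)c(OS(=O)(=O)O)c(O)c12 | intermediate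
26 | 2-(3,4-dihydroxyphenyl)-5,7-dihydroxy-4-oxo-4H-chromen-6-yl hydrogen sulfate | O=c1cc(-c2ccc(O)c(O)c2)oc2cc(O)c(OS(=O)(=O)O)c(O)c12 | target

## Step count and least certain steps

Total step count: 19. Longest linear sequence: 17 steps (steps 1–9 and 12–19, from 1). The ynal 15 is made in 2 steps (10–11) from 12.

**Step 8 (key step).** The most likely failure is protodemercuration of 9 before the aldol, which amounts to plain hydrolysis of the enol ether to an open-chain methyl ketone. β-Elimination of the benzyloxy group from the transient aldehyde is also possible, because a 2-deoxy aldehyde has acidic alpha hydrogens. The fallback separates ring opening from ring closure. It sets out from 8: mild aqueous acid (sulfonic acid resin, acetone/H2O, rt) would hydrolyse the enol ether and the glycoside to (3R,4S)-3-(benzyloxy)-4-[(tert-butyldimethylsilyl)oxy]-5-oxohexanal F1. An amine-catalysed intramolecular aldol (pyrrolidine/AcOH or L-proline, DMSO, rt) through the enamine of the methyl ketone would then form the same C4a–C8a bond and return to the route at 10.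

**Step 14.** The most likely failure is ring closure through the C5 enol oxygen instead of the C8a hydroxyl, which gives the isomeric γ-pyrone and, later, the 5,7,8-pattern. Acid-catalysed dehydration across C4a–C8a is a second risk. Both arise because the substrate is a 1,3-diketone with two oxygen nucleophiles within reach of C2. The fallback ties up the C5 oxygen. It sets out from 18: BF3·OEt2 (CH2Cl2, 0 °C) would give the difluoroboron chelate of 18 F2, in which O5 and the C4 oxygen are both bound to boron and the ynone is further activated. HF·pyridine would free the C8a hydroxyl, which is then the only oxygen able to add to C2, giving the difluoroboron chelate of 20 F3. NaOAc in aqueous MeOH at 50 °C would release the diketone and return to the route at 20.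

**Step 15.** The most likely failure is slow hydride transfer, so that the heat needed and the acidic hydroquinone formed cause loss of the C7 benzyloxy or the C6 silyloxy group. The fallback replaces hydride abstraction by α-selenenylation and selenoxide elimination. It sets out from 20: PhSeCl and pyridine (CH2Cl2, 0 °C) should selenenylate the nucleophilic C4a to give (6S,7R)-7-(benzyloxy)-2-[3,4-bis(benzyloxy)phenyl]-6-[(tert-butyldimethylsilyl)oxy]-4a-(phenylselanyl)-6,7,8,8a-tetrahydro-4H-chromene-4,5(4aH)-dione F4. A cis ring fusion is expected, which places selenium syn to the C8a hydrogen. H2O2 at 0 °C would then bring about syn elimination of the selenoxide toward C8a, the only β-hydrogen available, and return to the route at 21.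

**Step 16 (with step 17).** The most likely failure is loss of the C7 benzyloxy group by enolization of the C5 ketone toward C6 or C8 during or after desilylation; this aromatizes ring A without O7. The free acyloin 22 is the most elimination-prone compound of the route. The fallback aromatizes with the silyl ether still in place. It sets out from 21: DDQ in 1,4-dioxane at 80 °C would dehydrogenate C6–C7 through the C5 enol (hydride from C7, alpha to the benzyloxy group) to give 7-(benzyloxy)-2-[3,4-bis(benzyloxy)phenyl]-6-[(tert-butyldimethylsilyl)oxy]-5-hydroxy-4H-chromen-4-one F5. Bu4NF buffered with AcOH in THF would then cleave the aryl silyl ether and return to the route at 24.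

## Further compounds

F1 | step 8 | (3R,4S)-3-(benzyloxy)-4-[(tert-butyldimethylsilyl)oxy]-5-oxohexanal | O=CC[C@@H](OCc1ccccc1)[C@H](O[Si](C)(C)C(C)(C)C)C(C)=O
F2 | step 14 | difluoroboron chelate of 18 | F[B-]1(F)OC2=C(C(O[Si](CC)(CC)CC)C[C@@H](OCc3ccccc3)[C@@H]2O[Si](C)(C)C(C)(C)C)C(C#Cc2ccc(OCc3ccccc3)c(OCc3ccccc3)c2)=[O+]1
F3 | step 14 | difluoroboron chelate of 20 | F[B-]1(F)OC2=C3C(C[C@@H](OCc4ccccc4)[C@@H]2O[Si](C)(C)C(C)(C)C)OC(c2ccc(OCc4ccccc4)c(OCc4ccccc4)c2)=CC3=[O+]1
F4 | step 15 | (6S,7R)-7-(benzyloxy)-2-[3,4-bis(benzyloxy)phenyl]-6-[(tert-butyldimethylsilyl)oxy]-4a-(phenylselanyl)-6,7,8,8a-tetrahydro-4H-chromene-4,5(4aH)-dione | O=C1C=C(c2ccc(OCc3ccccc3)c(OCc3ccccc3)c2)OC2C[C@@H](OCc3ccccc3)[C@H](O[Si](C)(C)C(C)(C)C)C(=O)C12[Se]c1ccccc1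
F5 | step 16 | 7-(benzyloxy)-2-[3,4-bis(benzyloxy)phenyl]-6-[(tert-butyldimethylsilyl)oxy]-5-hydroxy-4H-chromen-4-one | O=c1cc(-c2ccc(OCc3ccccc3)c(OCc3ccccc3)c2)oc2cc(OCc3ccccc3)c(O[Si](C)(C)C(C)(C)C)c(O)c12
A1 | alternative 1 | 5-hydroxy-3',4'-bis(pivaloyloxy)flavone 6,7-cyclic sulfate | O=c1cc(-c2ccc(OC(=O)C(C)(C)C)c(OC(=O)C(C)(C)C)c2)oc2cc3OS(=O)(=O)Oc3c(O)c12
A2 | alternative 1 | 5,6,7-trihydroxy-3',4'-bis(pivaloyloxy)flavone | O=c1cc(-c2ccc(OC(=O)C(C)(C)C)c(OC(=O)C(C)(C)C)c2)oc2cc(O)c(O)c(O)c12
A3 | alternative 2 | 5,7,3',4'-tetrakis(benzyloxy)-6-hydroxyflavone | O=c1cc(-c2ccc(OCc3ccccc3)c(OCc3ccccc3)c2)oc2cc(OCc3ccccc3)c(O)c(OCc3ccccc3)c12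
A4 | alternative 2 | 1-[2,4-bis(benzyloxy)-3-hydroxyphenyl]-3-[3,4-bis(benzyloxy)phenyl]propane-1,3-dione | O=C(CC(=O)c1ccc(OCc2ccccc2)c(OCc2ccccc2)c1)c1ccc(OCc2ccccc2)c(O)c1OCc1ccccc1
A5 | alternative 3 | 1-[2,4-bis(benzyloxy)-6-hydroxy-3-(methoxymethoxy)phenyl]-3-[3,4-bis(benzyloxy)phenyl]prop-2-yn-1-one | O=C(C#Cc1ccc(OCc2ccccc2)c(OCc2ccccc2)c1)c1c(O)cc(OCc2ccccc2)c(OCOC)c1OCc1ccccc1
A6 | alternative 3 | 3-[3,4-bis(benzyloxy)phenyl]prop-2-ynoic acid | OC(=O)C#Cc1ccc(OCc2ccccc2)c(OCc2ccccc2)c1
A7 | alternative 3 | 3,5-bis(benzyloxy)-4-(methoxymethoxy)-2-(trimethylsilyl)phenyl trifluoromethanesulfonate | C[Si](C)(C)c1c(OS(=O)(=O)C(F)(F)F)cc(OCc2ccccc2)c(OCOC)c1OCc1ccccc1
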